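The readings were generated by integration for an exercise; noise was put on by code.

Maple, alder, ash and cedar take the same amounts, 0.050 M of each substrate, 0.100 M of reagent and 0.10 mM of free catalyst, so the choice to make is the temperature.

| setting | spring | winter | summer | maple | alder | ash | cedar |
|---|---|---|---|---|---|---|---|
| left-handed substrate | 0.050 M | 0.050 M | 0.050 M | 0.050 M | 0.050 M | 0.050 M | 0.050 M |
| right-handed substrate | 0.050 M | 0.050 M | 0.050 M | 0.050 M | 0.050 M | 0.050 M | 0.050 M |
| reagent | 0.10 M | 0.10 M | 0.15 M | 0.100 M | 0.100 M | 0.100 M | 0.100 M |
| free catalyst | 0.050 mM | 0.075 mM | 0.10 mM | 0.10 mM | 0.10 mM | 0.10 mM | 0.10 mM |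
| temperature | 18 °C | 45 °C | 18 °C | 30 °C | 55 °C |  | 5 °C |
| remark | run made earlier | run made earlier | run made earlier |  |  | at 5 °C until 20 min, from then on at 55 °C |  |
| time |  |  |  | 30 min | 30 min | 30 min | 30 min |

| run | time / min | left-handed product / % | right-handed product / % | left-handed substrate / % |
|---|---|---|---|---|
| spring | 5.00 | 16.0 | 0.2 | 33.3 |
| spring | 10.0 | 26.5 | 1.7 | 22.6 |
| spring | 25.0 | 45.6 | 5.0 | 3.9 |
| spring | 80.0 | 50.2 | 14.9 | 0 |
| winter | 1.33 | 17.0 | 4.7 | 34.0 |
| winter | 3.00 | 30.6 | 10.6 | 20.4 |
| winter | 8.00 | 44.0 | 21.3 | 4.6 |
| winter | 20.0 | 49.7 | 32.7 | 1.2 |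
| summer | 5.00 | 34.5 | 2.8 | 15.5 |
| summer | 10.0 | 47.1 | 7.6 | 3.6 |
| summer | 25.0 | 49.8 | 18.0 | 0 |
| summer | 80.0 | 49.5 | 36.8 | 0.8 |

(each reading ± 0.5 percentage points)

- free catalyst is single-handed; left-handed substrate and right-handed substrate are mirror images of each other, charged as a racemate, each of them at the stated concentration
- an excess is the difference of the two amounts in percent of their sum
- an excess is below zero if the other one leads

1. the flask with the highest excess of left-handed product over right-handed product ("all alike" if they lie within 1.5 percentage points) (maple / alder / ash / cedar / all alike)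
2. excess of left-handed product over right-handed product at the end, maple
3. excess of left-handed product over right-handed product at the end, alder
4. excess of left-handed product over right-handed product at the end, ash
5. excess of left-handed product over right-handed product at the end, cedar

We compare the two substrates by the selectivity factor s = ln a / ln b, where a and b are the fractions of left-handed and right-handed substrate still unreacted. Right-handed substrate is read as its charge less right-handed product. Then ln b = ln a / s, and the excess of left-handed product is (b − a)/(2 − a − b).

Spring at 25.0 min reads s = 24.2, and winter at 8.00 min reads 4.30. Summer, at the temperature of spring but with 0.15 M of reagent and 0.10 mM of free catalyst, reads 16.0 at 10.0 min, lower than spring. We therefore use spring and winter, which carry the 0.100 M of reagent of the new flasks, although they hold 0.050 mM and 0.075 mM of free catalyst where the new flasks hold 0.10 mM.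

Setting that difference of free catalyst aside as an assumption of ours, their two readings give ln s a slope equal to an activation-energy difference of 49.3 kJ/mol. Extended as an estimate past the two measured temperatures, that line puts s at 62.7 at 5 °C, and the selectivity factor at 55 °C at 2.44.

Spring left 7.80 % of its left-handed substrate at 25.0 min, so we take a = 10.0 % as our own stage of comparison. There we reckon an excess of 92.3 % for cedar and 19.1 % for alder. Ash ends at 55 °C, so we expect it below cedar too. We would charge cedar.

The forecast chose cedar, with 34 % for maple, 7 % for alder, 22 % for ash and 88 % for cedar, holding that “selectivity falls sharply with heat”.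

The flasks give 33.9 % in maple, 3.99 % in alder, 15.1 % in ash and 90.4 % in cedar, so cedar leads.

    2 free catalyst ⇌ resting dimer, settled at all times (K = 16600 /M, ΔH = −18.0 kJ/mol)
    free catalyst + left-handed substrate ⇌ catalyst intermediate A (K = 520 /M, k = 8340 /M/min, Ea = 45.0 kJ/mol, ΔH = −41.0 kJ/mol)
    reagent + catalyst intermediate A → free catalyst + left-handed product (k = 352 /M/min, Ea = 51.0 kJ/mol)
    free catalyst + right-handed substrate ⇌ catalyst intermediate B (K = 8.04 /M, k = 1.06 × 10⁵ /M/min, Ea = 40.0 kJ/mol, ΔH = 33.0 kJ/mol)
    reagent + catalyst intermediate B → free catalyst + right-handed product (k = 163 /M/min, Ea = 39.0 kJ/mol)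
    (constants at 5 °C)

Alder's remainders at 30.0 min read s = 2.23, beside our 2.44. Just after the start of alder, reagent was used through catalyst intermediate A 1.9 times as fast as through catalyst intermediate B. A neighbour of alder with 0.060 M of reagent can convert 60.0 % of the substrates. At 2.44, a = 25.0 % goes with b = 56.6 %, which is a conversion of 59.2 % and an excess of 26.7 %. Computed, at 30.0 min that neighbour's reagent, the limiting reagent, stands at 0.0474 % of its own charge, with 26 % of the charged left-handed substrate still there unbound and an excess of 24.0 %.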